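## Structural features

The target is a 2,3-dihydrobenzofuran: a benzene ring (ring A) fused through C3a and C7a to a five-membered O1–C2–C3 ring. Ring A carries a methoxy group at C7 and an (E)-prop-1-enyl group at C5. C2 bears a 3-hydroxy-4,5-dimethoxyphenyl group (ring B) and the neighbouring C3 bears a methyl group. The two adjacent stereocentres are both S, and the aryl and methyl groups are trans.

Three groups are fragile. The free, electron-rich phenol of ring B is easily oxidised and nucleophilic. The styrene-type propenyl group is sensitive to acid, electrophilic oxidants and palladium hydrides, and must end up E. The C2–O1 bond is both a benzylic and an aryl ether bond and can ionise under acid, which would scramble C2.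

The real difficulty is to fix the contiguous C2/C3 pair in absolute and relative terms while attaching the three-atom unit O–C2–C3 to two neighbouring carbons of ring A. C5 is para to C7a, so a one-carbon acceptor there (an ester) can stand in for the propenyl group until late.

The key step exploits the fact that O1 and C3 sit on the adjacent ring A carbons C7a and C3a, with the C7 methoxy group on the other flank of C7a. Ring A is therefore an ortho-methoxy aryl iodide (iodine at C7a, free C–H at C3a). It can be annulated at its ipso and open ortho positions by the O–C2–C3 unit of a cis aryl methyl epoxide that already holds both stereocentres.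

## Logic of the disconnections

**12 to 11.** The phenolic O–H of ring B is replaced by an O–S bond. A free phenol would not survive the oxidations and the palladium chemistry earlier in the route, and the sulfonate also serves as the electron-withdrawing group that the key step needs. The gain is one protecting group that lasts from the first step to the last. The forward step must cleave O–S with a nucleophile at sulfur without touching the styrene or the benzylic ether.

**11 to 10.** The C=C bond of the C5 propenyl group is cut. This olefin would compete with norbornene for aryl–palladium species and would not survive an epoxidation, so it is made after the key step. The gain is that C5 carries only a one-carbon carbonyl group. The forward olefination must be E-selective and must not use a base that attacks the sulfonate.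

**10 to 9 to 8.** No skeletal bond is cut; the C5 carbon is taken back from the aldehyde through the alcohol to the methyl ester. The ester is inert under carbonate at high temperature and, being para to C7a, is an acceptor that should help both C–I insertion and C–O reductive elimination. The forward reduction must spare the aryl sulfonate, and the oxidation must stop at the aldehyde.

**8 to 6 and 7.** The C3–C3a bond and the O1–C7a bond are cut together. Both go to adjacent ring A carbons, one of which can be a C–I carbon and the other a C–H carbon, with the C7 methoxy group as the ortho substituent that norbornene catalysis requires. The gain is the largest in the route: two fragments of similar size, one ring and two skeletal bonds in one operation, and both stereocentres delegated to 6.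

- The forward step must open 6 at its methyl-bearing carbon with inversion, and must never ionise the benzylic carbon.
- The geometry at C2 is unchanged; its descriptor goes from R in 6 to S in 8 only because C3 drops below ring B in priority once its oxygen is replaced by carbon. The configurational bookkeeping, cis-(2R,3S) in 6 to trans-(2S,3S) in 8, was re-derived and is consistent; no structure needed correction.
- A triarylphosphine is chosen for the key step so that the aryl sulfonate of 6 is not activated by palladium.

**6 to 5.** Both C–O bonds of the epoxide are cut. Cis-disubstituted aryl alkyl olefins are the best substrate class for (salen)manganese epoxidation, so both stereocentres arise from an achiral olefin in one catalytic step. The forward step must be enantioselective and stereospecific (cis retained), which also requires geometrically pure 5.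

**5 to 2 and 3 (through 4).** The olefinic C=C bond is cut. This leads to an aromatic aldehyde and a two-carbon phosphonium salt, both simple. The forward Wittig reaction must be run under kinetic, lithium-free conditions to give the Z-olefin.

**2 to 1.** The O–S bond is cut, leading to the commercial hydroxy aldehyde. The only demand is clean O-sulfonylation in the presence of the aldehyde.

## Other disconnections considered

**Alternative 1:** The cut is the bond between C3 and its methyl carbon, made together with a temporary bond from that carbon to C2.

- Forward key step: an engineered myoglobin carbene transferase (a heme protein used in whole cells) would transfer the carbene of ethyl diazoacetate A2 to the C2=C3 bond of 5-bromo-7-methoxybenzofuran A1. The product would be the exo cyclopropane A3, with the furan ring dearomatised and C3 already configured as in the target.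
- In favour: carbene transfer to benzofurans by such proteins is an established reaction class, so on precedent this key step is better founded than the chosen one. It is catalytic in the chiral agent and starts from a flat, easily made substrate. Later opening of the donor–acceptor cyclopropane at C2, anti to the C3 substituent, should give the trans relationship by substrate control; on this point it is the equal of the chosen plan.
- Against: the key step makes only one bond of the target skeleton, and the carbene brings an ester carbon that the target lacks.
  - The C2–aryl bond must then be forged with a ring B aryl–metal reagent, because the required position of ring B (para to its central oxygen) is not the one a Friedel–Crafts reaction would use.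
  - The acetic ester side chain must be hydrolysed and decarboxylated down to the methyl group, the bromide exchanged for the propenyl group, and the phenol unmasked.
  - The protein is not an off-the-shelf reagent.
- Comparison: in structure the chosen plan is more convergent (two skeletal bonds and the ring in one step, every carbon of both fragments kept). In mechanism the concerted iron-carbene addition is safer than the unproven epoxide opening. In step economy the alternative is longer, an estimated ten or more operations against eight.

**Alternative 2:** The cut is the C2–C3 bond.

- Forward key step: one enantiomer of Rh2(PTTL)4, dirhodium tetrakis(N-phthaloyl-tert-leucinate), would decompose the aryldiazoacetate A4. The ring A carbene would insert into the benzylic ether C–H bond five atoms away and close the dihydrofuran ring as the cis ester A5, with C2 as in the target.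
- In favour: both stereocentres are created in one catalyst-controlled step. This is better than the chosen plan, which creates them in one step and transfers them in another. The reaction class is established for 2-aryl-2,3-dihydrobenzofuran-3-carboxylates, so precedent is again better. The electron-rich, MOM-protected ring B activates the C–H bond, whereas the chosen plan has to deactivate ring B.
- Against: the relative configuration is cis and C3 carries a methoxycarbonyl group, not a methyl group.
  - C3 must be epimerised through an ester enolate that can also open the ring by β-elimination of the phenoxide.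
  - The ester must be taken down to the methyl group in three operations (reduction, activation, hydride displacement).
  - The bromide must be exchanged for the propenyl group and the MOM group removed.
  - A4 itself needs a multi-step preparation that ends in a diazo transfer.
- Comparison: in structure the route is linear and its key step makes one skeletal bond. In mechanism the metal-carbene C–H insertion is well understood and more reliable than the chosen key step. In step economy it is clearly longer, an estimated twelve operations against eight.

**Alternative 3:** The cut is the C3–C3a bond, traced back to a 1,2-aryl shift.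

- Forward key step: PhI(OAc)2 (trivalent iodine) with H2SO4 in HC(OMe)3 would convert the enantiopure flavanone A6 into its enol ether and iodinate C3. Ring A carbon C4a would then migrate from C4 to C3 as the iodane leaves, contracting the pyranone to the trans ester A7.
- In favour: the reaction class is known for flavanones, is metal-free and uses cheap reagents. It gives the trans ring directly, the equal of the chosen plan. It tolerates the same mesylate protecting group and leaves the C2–O bond untouched.
- Against: C2 of A6 is the only source of chirality, and a flavanone can lose it by reversible ring opening to the chalcone in strong acid.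
  - Dehydrogenation to the flavone and migration of ring B are the typical competing paths.
  - The extruded carbon ends as an ester that needs three operations to become the methyl group.
  - The bromide must still be exchanged for the propenyl group.
  - A6 must first be assembled and made enantiopure.
- Comparison: in structure the key step makes one skeletal bond and re-forms a ring; it does not join two fragments. In mechanism the cationic 1,2-shift is better supported than the chosen key step, but it runs in strong acid where the chosen plan stays basic throughout. In step economy it is longer, an estimated ten operations or more against eight.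

Key step: step 4

Assumptions (remarks on the chemistry):
- The (R,R) enantiomer of the (salen)manganese chloride catalyst is taken to give the (2R,3S) epoxide from 5, by analogy with the sense of induction of this catalyst class on cis-β-methylstyrene and indene. If 5 responds in the opposite sense, the (S,S) catalyst is used.
- 5-(Ethylsulfonyl)-1-phenyl-1H-tetrazole is treated as a purchasable reagent.
- Enantiomeric enrichment by crystallisation is foreseen at 6 or 8 if needed.

Step 1
Reactants: 1 3-hydroxy-4,5-dimethoxybenzaldehyde
Product: 2 5-formyl-2,3-dimethoxyphenyl methanesulfonate
Conditions: MsCl, Et3N, CH2Cl2, 0 °C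
Reagents that add atoms: methanesulfonyl chloride, CS(=O)(=O)Cl
Why: O-sulfonylation of the phenol; the aldehyde is inert, and the sulfonate turns an oxidisable, nucleophilic phenol into a robust electron-withdrawing group that is needed again in step 4.

Step 2
Reactants: 2 5-formyl-2,3-dimethoxyphenyl methanesulfonate; 3 ethyltriphenylphosphonium bromide
Product: 5 2,3-dimethoxy-5-[(Z)-prop-1-enyl]phenyl methanesulfonate, via ethylidenetriphenylphosphorane 4 (not isolated)
Conditions: 3, KN(SiMe3)2, THF, 0 °C; then 2, −78 °C → rt
Reagents that add atoms: none
Why: Wittig olefination with a non-stabilised ylide under lithium-free conditions, where kinetic, irreversible formation of the cis-oxaphosphetane leads to the Z-olefin; reaction at −78 °C lets carbonyl addition outrun deprotonation of the mesyl methyl group. Any E-isomer is a poor substrate for step 3 and should be left behind there.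

Step 3
Reactants: 5 2,3-dimethoxy-5-[(Z)-prop-1-enyl]phenyl methanesulfonate
Product: 6 (2R,3S)-2-[3,4-dimethoxy-5-(methylsulfonyloxy)phenyl]-3-methyloxirane (cis)
Conditions: (R,R)-N,N′-bis(3,5-di-tert-butylsalicylidene)-1,2-cyclohexanediaminomanganese chloride (5 mol %), 4-phenylpyridine N-oxide, aq. NaOCl (pH 11.3), CH2Cl2, 0 °C
Reagents that add atoms: sodium hypochlorite, [Na+].[O-]Cl
Why: Jacobsen–Katsuki epoxidation, in which an oxo species of pentavalent manganese formed from the trivalent manganese salen complex and hypochlorite transfers oxygen to the cis-olefin in a side-on approach; cis aryl alkyl olefins are the best substrate class for it. Both stereocentres (benzylic carbon R, methyl-bearing carbon S) are set by the catalyst, and the N-oxide ligand and low temperature should suppress the bond rotation that would leak to the trans-epoxide.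

Step 4
Reactants: 6 (2R,3S)-2-[3,4-dimethoxy-5-(methylsulfonyloxy)phenyl]-3-methyloxirane; 7 methyl 4-iodo-3-methoxybenzoate
Product: 8 methyl (2S,3S)-2-[3,4-dimethoxy-5-(methylsulfonyloxy)phenyl]-7-methoxy-3-methyl-2,3-dihydrobenzofuran-5-carboxylate
Conditions: Pd(OAc)2 (10 mol %), tri(2-furyl)phosphine (22 mol %), norbornene (1 equiv), Cs2CO3 (2 equiv), 6 (1.5 equiv), NMP, 100 °C
Reagents that add atoms: none
Why: Proposed new method: zerovalent palladium inserts into the C–I bond of 7, norbornene inserts into the aryl–palladium bond, and carbonate-assisted ortho C–H palladation (the C7 methoxy group blocks the other ortho site) gives the five-membered aryl–norbornyl palladacycle of divalent palladium; this palladacycle attacks 6 in an SN2 manner at the methyl-bearing carbon (alkyl complex of tetravalent palladium, inversion), reductive elimination forms C3–C3a, and β-carbon elimination expels norbornene. The closest known reaction type is the palladium/norbornene (Catellani-type) annulation of ortho-substituted aryl iodides with terminal epoxides to 2-substituted 2,3-dihydrobenzofurans; opening an internal cis aryl methyl epoxide at its non-benzylic carbon is the unproven extension. The dihydrofuran ring is closed by intramolecular C(aryl)–O reductive elimination at the ipso carbon C7a from a six-membered aryl(alkoxo)palladium chelate, which the para ester should accelerate. No stereocentre is created: C3 comes from the epoxide with inversion and C2 with retention because its C–O bond is never broken, so the cis-epoxide maps onto the trans-(2S,3S) ring. The selectivity needed is opening at the methyl carbon and not at the benzylic carbon; the meta mesylate and the flanked, twisted para methoxy group make ring B a poor cation stabiliser, carbonate keeps the medium free of acid, and the bulky, soft palladacycle should prefer the less encumbered, non-conjugated carbon. Selectivity for C–I over C–OMs is secured by the triarylphosphine, which does not activate aryl sulfonates.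

Step 5
Reactants: 8 methyl (2S,3S)-2-[3,4-dimethoxy-5-(methylsulfonyloxy)phenyl]-7-methoxy-3-methyl-2,3-dihydrobenzofuran-5-carboxylate
Product: 9 5-[(2S,3S)-5-(hydroxymethyl)-7-methoxy-3-methyl-2,3-dihydrobenzofuran-2-yl]-2,3-dimethoxyphenyl methanesulfonate
Conditions: i-Bu2AlH (2.5 equiv), CH2Cl2, −78 → 0 °C; aq. potassium sodium tartrate
Reagents that add atoms: none
Why: Reduction of the methyl ester to the primary benzylic alcohol by an electrophilic aluminium hydride; at low temperature the aryl sulfonate, the aryl ethers and the two stereocentres should not be touched.

Step 6
Reactants: 9 5-[(2S,3S)-5-(hydroxymethyl)-7-methoxy-3-methyl-2,3-dihydrobenzofuran-2-yl]-2,3-dimethoxyphenyl methanesulfonate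
Product: 10 5-[(2S,3S)-5-formyl-7-methoxy-3-methyl-2,3-dihydrobenzofuran-2-yl]-2,3-dimethoxyphenyl methanesulfonate
Conditions: MnO2, CH2Cl2, rt
Reagents that add atoms: none
Why: Heterogeneous MnO2 oxidation is selective for benzylic alcohols and stops at the aldehyde; the benzylic C–H bonds of the dihydrofuran ring and the sulfonate should not react.

Step 7
Reactants: 10 5-[(2S,3S)-5-formyl-7-methoxy-3-methyl-2,3-dihydrobenzofuran-2-yl]-2,3-dimethoxyphenyl methanesulfonate
Product: 11 2,3-dimethoxy-5-[(2S,3S)-7-methoxy-3-methyl-5-[(E)-prop-1-enyl]-2,3-dihydrobenzofuran-2-yl]phenyl methanesulfonate
Conditions: 5-(ethylsulfonyl)-1-phenyl-1H-tetrazole, KN(SiMe3)2, DME, −60 °C; then 10, −60 °C → rt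
Reagents that add atoms: 5-(ethylsulfonyl)-1-phenyl-1H-tetrazole, CCS(=O)(=O)c1nnnn1-c1ccccc1
Why: Julia–Kocienski olefination, in which the potassium sulfonyl carbanion adds to the aldehyde and the adduct undergoes Smiles rearrangement and anti-periplanar loss of SO2 and tetrazololate; the open transition state favoured by potassium in DME leads to the E-olefin. Pre-metalation of the sulfone keeps free base away from the mesylate, and C2 and C3 carry no acidic hydrogen.

Step 8
Reactants: 11 2,3-dimethoxy-5-[(2S,3S)-7-methoxy-3-methyl-5-[(E)-prop-1-enyl]-2,3-dihydrobenzofuran-2-yl]phenyl methanesulfonate
Product: 12 5-[(2S,3S)-7-methoxy-3-methyl-5-[(E)-prop-1-enyl]-2,3-dihydrobenzofuran-2-yl]-2,3-dimethoxyphenol (the target)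
Conditions: KOH, MeOH/1,4-dioxane/H2O, 60 °C, argon; then aq. HCl to pH 5
Reagents that add atoms: none
Why: Hydroxide attacks the sulfonyl sulfur and releases the phenoxide (S–O cleavage), so the aryl C–O bond and the rest of the skeleton stay intact. The conjugated (E)-propenyl group is stable to base, C2 and C3 have no acidifying group so the trans configuration is kept, and exclusion of air protects the phenoxide.

## Compound list

1 | 3-hydroxy-4,5-dimethoxybenzaldehyde | O=Cc1cc(O)c(OC)c(OC)c1 | starting material
2 | 5-formyl-2,3-dimethoxyphenyl methanesulfonate | O=Cc1cc(OS(C)(=O)=O)c(OC)c(OC)c1 | intermediate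
3 | ethyltriphenylphosphonium bromide | CC[P+](c1ccccc1)(c1ccccc1)c1ccccc1.[Br-] | starting material
4 | ethylidenetriphenylphosphorane | CC=P(c1ccccc1)(c1ccccc1)c1ccccc1 | intermediate
5 | 2,3-dimethoxy-5-[(Z)-prop-1-enyl]phenyl methanesulfonate | C/C=C\c1cc(OS(C)(=O)=O)c(OC)c(OC)c1 | intermediate
6 | (2R,3S)-2-[3,4-dimethoxy-5-(methylsulfonyloxy)phenyl]-3-methyloxirane (cis) | C[C@@H]1O[C@@H]1c1cc(OS(C)(=O)=O)c(OC)c(OC)c1 | intermediate
7 | methyl 4-iodo-3-methoxybenzoate | COC(=O)c1ccc(I)c(OC)c1 | starting material
8 | methyl (2S,3S)-2-[3,4-dimethoxy-5-(methylsulfonyloxy)phenyl]-7-methoxy-3-methyl-2,3-dihydrobenzofuran-5-carboxylate (trans) | COC(=O)c1cc(OC)c2c(c1)[C@H](C)[C@@H](c1cc(OS(C)(=O)=O)c(OC)c(OC)c1)O2 | intermediate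
9 | 5-[(2S,3S)-5-(hydroxymethyl)-7-methoxy-3-methyl-2,3-dihydrobenzofuran-2-yl]-2,3-dimethoxyphenyl methanesulfonate | OCc1cc(OC)c2c(c1)[C@H](C)[C@@H](c1cc(OS(C)(=O)=O)c(OC)c(OC)c1)O2 | intermediate
10 | 5-[(2S,3S)-5-formyl-7-methoxy-3-methyl-2,3-dihydrobenzofuran-2-yl]-2,3-dimethoxyphenyl methanesulfonate | O=Cc1cc(OC)c2c(c1)[C@H](C)[C@@H](c1cc(OS(C)(=O)=O)c(OC)c(OC)c1)O2 | intermediate
11 | 2,3-dimethoxy-5-[(2S,3S)-7-methoxy-3-methyl-5-[(E)-prop-1-enyl]-2,3-dihydrobenzofuran-2-yl]phenyl methanesulfonate | C/C=C/c1cc(OC)c2c(c1)[C@H](C)[C@@H](c1cc(OS(C)(=O)=O)c(OC)c(OC)c1)O2 | intermediate
12 | 5-[(2S,3S)-7-methoxy-3-methyl-5-[(E)-prop-1-enyl]-2,3-dihydrobenzofuran-2-yl]-2,3-dimethoxyphenol (trans) | C/C=C/c1cc(OC)c2c(c1)[C@H](C)[C@@H](c1cc(O)c(OC)c(OC)c1)O2 | target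

## Step count and least certain steps

Total step count: 8. Longest linear sequence: 8 steps (1 → 2 → 5 → 6 → 8 → 9 → 10 → 11 → 12); 3 and 7 are purchased and enter in steps 2 and 4.

**Step 4 (key step, proposed new method).**
- What may go wrong: the internal epoxide may open at the benzylic carbon, or the palladacycle may not engage the hindered internal epoxide at all and may decay by benzocyclobutene formation or ortho-arylation with a second molecule of 7. Zerovalent palladium may also isomerise the epoxide to a ketone, and β-hydride elimination of the palladium alkoxide may outrun C–O closure. The cause is that an internal epoxide is far less electrophilic than a terminal one and its benzylic carbon is electronically the more activated site.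
- Fallback, known reactions only, setting out from 2 and returning at 8:
  - EtMgBr (THF, −78 °C) adds to 2 to give racemic 1-[3,4-dimethoxy-5-(methylsulfonyloxy)phenyl]propan-1-ol F1, which MnO2 oxidises to 1-[3,4-dimethoxy-5-(methylsulfonyloxy)phenyl]propan-1-one F2.
  - Commercial methyl 3-bromo-4-hydroxy-5-methoxybenzoate F3 is protected (MOMCl, i-Pr2NEt) as methyl 3-bromo-5-methoxy-4-(methoxymethoxy)benzoate F4.
  - Palladium-catalysed ketone α-arylation of F2 with F4 (Pd2(dba)3, Xantphos, K3PO4, toluene, 90 °C) makes the C3–C3a bond. It gives the racemic, configurationally labile ketone methyl 3-{1-[3,4-dimethoxy-5-(methylsulfonyloxy)phenyl]-1-oxopropan-2-yl}-5-methoxy-4-(methoxymethoxy)benzoate F5.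
  - Noyori–Ikariya transfer hydrogenation under dynamic kinetic resolution (RuCl(p-cymene)[(S,S)-TsDPEN], HCO2H/Et3N) should reduce the epimerising ketone to methyl 3-{(1S,2S)-1-[3,4-dimethoxy-5-(methylsulfonyloxy)phenyl]-1-hydroxypropan-2-yl}-5-methoxy-4-(methoxymethoxy)benzoate F6. The catalyst chooses the carbonyl face and a Felkin–Anh-type preference chooses the α-centre; the catalyst antipode is selected so that the methyl-bearing carbon is S.
  - CF3CO2H in CH2Cl2 then removes the MOM group and closes the O1–C2 bond through the benzylic cation, with the C3 methyl group directing ring B trans, which gives 8. Only the methyl-bearing centre of F6 has to be correct, since the carbinol centre is ionised.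

**Step 3.**
- What may go wrong: leakage from cis to trans epoxide through bond rotation in the stepwise, radical-type oxygen transfer, and incomplete facial selectivity. Both lower the stereochemical purity that step 4 passes on unchanged.
- Fallback from 5 back to 6: an organocatalytic dioxirane epoxidation of the Shi type (carbohydrate-derived oxazolidinone ketone of the appropriate enantiomeric series, KHSO5 as its triple salt, K2CO3 buffer, MeCN/dimethoxymethane, 0 °C). Its concerted spiro transition state cannot scramble olefin geometry. It makes no new compound (F0).

**Step 7.**
- What may go wrong: incomplete E-selectivity, because addition of the sulfonyl carbanion to an aromatic aldehyde is only partly diastereoselective, and attack of the amide base on the mesyl group.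
- Fallback from 10 back to 11: Takai–Utimoto ethylidenation (CrCl2, CH3CHI2, THF, rt), a non-basic organochromium olefination known to favour E-olefins with aromatic aldehydes. It makes no new compound (F0).

**Step 2.**
- What may go wrong: the basic ylide may deprotonate the mesyl methyl group, with loss of the protecting group through a sulfene, and Z-selectivity may be incomplete. The second is partly absorbed by step 3, where the E-olefin reacts slowly.
- Fallback from 1 back to 5, reversing the order of the first two steps: 1 is treated with two equivalents of 4 (from 3 and KN(SiMe3)2, THF, −78 °C → rt). The phenoxide protects itself and the Wittig reaction should give 2,3-dimethoxy-5-[(Z)-prop-1-enyl]phenol F7. This is then mesylated (MsCl, Et3N, CH2Cl2, 0 °C) to 5.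

## Further compounds

F1 | step 4 | 1-[3,4-dimethoxy-5-(methylsulfonyloxy)phenyl]propan-1-ol (racemic) | CCC(O)c1cc(OS(C)(=O)=O)c(OC)c(OC)c1
F2 | step 4 | 1-[3,4-dimethoxy-5-(methylsulfonyloxy)phenyl]propan-1-one | CCC(=O)c1cc(OS(C)(=O)=O)c(OC)c(OC)c1
F3 | step 4 | methyl 3-bromo-4-hydroxy-5-methoxybenzoate | COC(=O)c1cc(Br)c(O)c(OC)c1
F4 | step 4 | methyl 3-bromo-5-methoxy-4-(methoxymethoxy)benzoate | COCOc1c(Br)cc(C(=O)OC)cc1OC
F5 | step 4 | methyl 3-{1-[3,4-dimethoxy-5-(methylsulfonyloxy)phenyl]-1-oxopropan-2-yl}-5-methoxy-4-(methoxymethoxy)benzoate (racemic) | COC(=O)c1cc(OC)c(OCOC)c(c1)C(C)C(=O)c1cc(OS(C)(=O)=O)c(OC)c(OC)c1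
F6 | step 4 | methyl 3-{(1S,2S)-1-[3,4-dimethoxy-5-(methylsulfonyloxy)phenyl]-1-hydroxypropan-2-yl}-5-methoxy-4-(methoxymethoxy)benzoate | COC(=O)c1cc(OC)c(OCOC)c(c1)[C@H](C)[C@H](O)c1cc(OS(C)(=O)=O)c(OC)c(OC)c1
F0 | step 3 | none | none
F0 | step 7 | none | none
F7 | step 2 | 2,3-dimethoxy-5-[(Z)-prop-1-enyl]phenol | C/C=C\c1cc(O)c(OC)c(OC)c1
A1 | alternative 1 | 5-bromo-7-methoxybenzofuran | COc1cc(Br)cc2ccoc12
A2 | alternative 1 | ethyl diazoacetate | CCOC(=O)C=[N+]=[N-]
A3 | alternative 1 | ethyl (1R,1aR,6bS)-5-bromo-3-methoxy-1a,6b-dihydro-1H-cyclopropa[b]benzofuran-1-carboxylate (exo) | CCOC(=O)[C@H]1[C@@H]2Oc3c(OC)cc(Br)cc3[C@H]12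
A4 | alternative 2 | methyl 2-{5-bromo-2-[(3,4-dimethoxy-5-(methoxymethoxy)phenyl)methoxy]-3-methoxyphenyl}-2-diazoacetate | COC(=O)C(=[N+]=[N-])c1cc(Br)cc(OC)c1OCc1cc(OCOC)c(OC)c(OC)c1
A5 | alternative 2 | methyl (2S,3R)-5-bromo-2-[3,4-dimethoxy-5-(methoxymethoxy)phenyl]-7-methoxy-2,3-dihydrobenzofuran-3-carboxylate (cis) | Brc1cc(OC)c2c(c1)[C@@H](C(=O)OC)[C@@H](c1cc(OCOC)c(OC)c(OC)c1)O2
A6 | alternative 3 | (2S)-6-bromo-2-[3,4-dimethoxy-5-(methylsulfonyloxy)phenyl]-8-methoxychroman-4-one | O=C1C[C@@H](c2cc(OS(C)(=O)=O)c(OC)c(OC)c2)Oc2c(OC)cc(Br)cc12
A7 | alternative 3 | methyl (2S,3S)-5-bromo-2-[3,4-dimethoxy-5-(methylsulfonyloxy)phenyl]-7-methoxy-2,3-dihydrobenzofuran-3-carboxylate (trans) | Brc1cc(OC)c2c(c1)[C@H](C(=O)OC)[C@@H](c1cc(OS(C)(=O)=O)c(OC)c(OC)c1)O2
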